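**Strategy.** The pyranone ring is assembled late by a [3+3] union. Ring A enters as a phenol-derived O1/C4a 1,3-dinucleophile, and C2–C3–C4 as an aldol-derived 1,3-dielectrophile (benzylic carbinol plus Weinreb amide) that already carries C3 as its (R)-methoxy centre. In one pot the ortho-lithiated phenoxide is acylated (C4–C4a) and, on acidification, the phenol oxygen closes onto the ionised benzylic carbon (O1–C2). The step exploits the 2,5-dioxygenated 4-methoxyphenyl B ring, which makes C2 a stabilised cation, so that C2 settles trans to C3 in the six-membered ring. Benzyl ethers mask the B-ring hydroquinone until a final hydrogenolysis.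

Key step: step 7

Remark: chromanone numbering is O1, C2, C3, C4, C4a, C5–C8, C8a, with primed B-ring positions; the target SMILES is read as the trans-(2R,3R) isomer.

Step 1
Reactants: 1 2-methoxybenzene-1,4-diol (methoxyhydroquinone)
Product: 2 1,4-bis(benzyloxy)-2-methoxybenzene
Conditions: BnBr, K2CO3, DMF, N2, rt
Reagents that add atoms: benzyl bromide (BrCc1ccccc1)
Why: Double Williamson etherification of the two phenolic hydroxyls under carbonate base should be clean, the inert atmosphere guarding the hydroquinone against air oxidation.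

Step 2
Reactants: 2 1,4-bis(benzyloxy)-2-methoxybenzene
Product: 4 2,5-bis(benzyloxy)-4-methoxybenzaldehyde, via aryl iminium chloride 3 (not isolated)
Conditions: POCl3, DMF, 0 → 70 °C; then aq. NaOAc
Reagents that add atoms: N,N-dimethylformamide (CN(C)C=O); water (O)
Why: Vilsmeier–Haack formylation should occur at the one position that is para to the methoxy group and ortho to a benzyloxy group, as in the formylation of 1,2,4-trimethoxybenzene, and hydrolysis of iminium 3 releases the aldehyde.

Step 3
Reactants: 5 (R)-4-benzyloxazolidin-2-one; 6 methoxyacetyl chloride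
Product: 8 (R)-4-benzyl-3-(2-methoxyacetyl)oxazolidin-2-one, via lithiated oxazolidinone 7 (not isolated)
Conditions: n-BuLi, THF, −78 °C; then 6, −78 → 0 °C
Reagents that add atoms: none
Why: N-acylation of the lithiated oxazolidinone with an acid chloride is the standard entry to Evans imides and does not touch the stereocentre.

Step 4
Reactants: 8 (R)-4-benzyl-3-(2-methoxyacetyl)oxazolidin-2-one; 4 2,5-bis(benzyloxy)-4-methoxybenzaldehyde
Product: 11 (R)-4-benzyl-3-[(2R,3S)-3-[2,5-bis(benzyloxy)-4-methoxyphenyl]-3-hydroxy-2-methoxypropanoyl]oxazolidin-2-one, via boron Z-enolate 9 (not isolated), via boron aldolate 10 (not isolated)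
Conditions: Bu2BOTf, i-Pr2NEt, CH2Cl2, −78 → 0 °C; then 4, −78 → 0 °C; then pH 7 buffer, MeOH, 30% H2O2, 0 °C
Reagents that add atoms: none
Why: Evans syn glycolate aldol reaction: the Z-boron enolate 9 reacts through a Zimmerman–Traxler chair in which the (R)-benzyl group of the dipole-opposed auxiliary shields one enolate face, which should set (2R,3S) in aldolate 10, released by the oxidative work-up.

Step 5
Reactants: 11 the (2R,3S) aldol imide
Product: 12 (2R,3S)-3-[2,5-bis(benzyloxy)-4-methoxyphenyl]-3-hydroxy-N,2-dimethoxy-N-methylpropanamide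
Conditions: MeNH(OMe)·HCl, AlMe3, CH2Cl2, 0 °C → rt; aq. Rochelle salt
Reagents that add atoms: N,O-dimethylhydroxylamine hydrochloride (CNOC.Cl)
Why: Weinreb aminolysis with the aluminium amide, directed by the β-aluminium alkoxide, cleaves the exocyclic imide carbonyl selectively under non-basic conditions, so the α-methoxy stereocentre should stay intact.

Step 6
Reactants: 13 3,4,5-trimethoxyphenol
Product: 14 2-bromo-3,4,5-trimethoxyphenol
Conditions: NBS (1.0 equiv), CH2Cl2, −78 → 0 °C
Reagents that add atoms: N-bromosuccinimide (O=C1CCC(=O)N1Br)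
Why: Electrophilic aromatic bromination of the strongly activated phenol; the two free positions are equivalent by symmetry and ortho to OH, so one equivalent of NBS at low temperature should give a single monobromide.

Step 7
Reactants: 14 2-bromo-3,4,5-trimethoxyphenol; 12 the (2R,3S) Weinreb amide
Product: 19 (2R,3R)-2-[2,5-bis(benzyloxy)-4-methoxyphenyl]-3,5,6,7-tetramethoxychroman-4-one, via dilithiated phenol 15 (not isolated), via lithium alkoxide 16 (not isolated), via tetrahedral adduct 17 (not isolated), via hydroxy ketone 18 (not isolated)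
Conditions: 14, n-BuLi (2.1 equiv), THF, −78 °C; 12, LiHMDS (1.0 equiv), THF, −78 °C; combine, −78 → 0 °C; then CF3CO2H (excess), −78 °C → rt
Reagents that add atoms: none
Why: Bromine–lithium exchange on the lithium phenoxide gives aryllithium 15, whose carbon adds to the Weinreb amide of alkoxide 16 to form the chelated adduct 17 (C4–C4a); acid collapses 17 to ketone 18 and ionises its benzylic carbinol, and the ortho phenol oxygen captures the cation (O1–C2). The closest known reactions are the Weinreb ketone synthesis with an ortho-lithiated phenoxide and the acid-mediated cycloetherification of 2'-hydroxy-β-oxygenated dihydrochalcones used for dihydroflavonols. The pyranone ring closes in a 6-exo-trig mode onto the quinone-methide-like cation (6-exo-tet if the displacement is concerted, which leads to the same trans product by inversion of the 3S carbinol). C3 (R) comes unchanged from the aldol, and C2 (R) is controlled by C3, because the reversible closure on the ortho/para-oxygenated benzylic cation should settle in the trans-diequatorial 2-aryl-3-methoxy chromanone. The step needs C-acylation before any cation exists and O- rather than C-alkylation: the order of addition secures the first, and the second follows because only O1 can reach C2 in a six-membered ring, while the Weinreb chelate and the fast intramolecular capture protect H-3 from enolisation or E1 loss.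

Step 8
Reactants: 19 the dibenzyl-protected flavanone
Product: 20 (2R,3R)-2-(2,5-dihydroxy-4-methoxyphenyl)-3,5,6,7-tetramethoxychroman-4-one (target)
Conditions: H2 (1 atm), 10% Pd/C, degassed EtOAc, rt
Reagents that add atoms: none
Why: Catalytic hydrogenolysis of the two aryl benzyl ethers under neutral conditions should free the hydroquinone without touching the ketone or epimerising C2/C3, as is standard for benzyl-protected flavanones.

**Compound list**

1 | 2-methoxybenzene-1,4-diol | COc1cc(O)ccc1O | starting material
2 | 1,4-bis(benzyloxy)-2-methoxybenzene | COc1cc(OCc2ccccc2)ccc1OCc1ccccc1 | intermediate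
3 | N-{[2,5-bis(benzyloxy)-4-methoxyphenyl]methylidene}-N-methylmethanaminium chloride | COc1cc(OCc2ccccc2)c(C=[N+](C)C)cc1OCc1ccccc1.[Cl-] | intermediate (not isolated)
4 | 2,5-bis(benzyloxy)-4-methoxybenzaldehyde | COc1cc(OCc2ccccc2)c(C=O)cc1OCc1ccccc1 | intermediate
5 | (R)-4-benzyloxazolidin-2-one | O=C1N[C@H](Cc2ccccc2)CO1 | starting material
6 | methoxyacetyl chloride | COCC(Cl)=O | starting material
7 | (R)-4-benzyl-3-lithiooxazolidin-2-one | [Li]N1[C@H](Cc2ccccc2)COC1=O | intermediate (not isolated)
8 | (R)-4-benzyl-3-(2-methoxyacetyl)oxazolidin-2-one | COCC(=O)N1[C@H](Cc2ccccc2)COC1=O | intermediate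
9 | (Z)-dibutylboron enolate of 8 | CCCCB(CCCC)O/C(=C\OC)N1[C@H](Cc2ccccc2)COC1=O | intermediate (not isolated)
10 | dibutylboron (2R,3S)-aldolate of 11 | O=C(N1[C@H](Cc2ccccc2)COC1=O)[C@H](OC)[C@@H](OB(CCCC)CCCC)c1cc(OCc2ccccc2)c(OC)cc1OCc1ccccc1 | intermediate (not isolated)
11 | (R)-4-benzyl-3-[(2R,3S)-3-[2,5-bis(benzyloxy)-4-methoxyphenyl]-3-hydroxy-2-methoxypropanoyl]oxazolidin-2-one | O=C(N1[C@H](Cc2ccccc2)COC1=O)[C@H](OC)[C@@H](O)c1cc(OCc2ccccc2)c(OC)cc1OCc1ccccc1 | intermediate
12 | (2R,3S)-3-[2,5-bis(benzyloxy)-4-methoxyphenyl]-3-hydroxy-N,2-dimethoxy-N-methylpropanamide | CON(C)C(=O)[C@H](OC)[C@@H](O)c1cc(OCc2ccccc2)c(OC)cc1OCc1ccccc1 | intermediate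
13 | 3,4,5-trimethoxyphenol | COc1cc(O)cc(OC)c1OC | starting material
14 | 2-bromo-3,4,5-trimethoxyphenol | COc1cc(O)c(Br)c(OC)c1OC | intermediate
15 | lithium 2-lithio-3,4,5-trimethoxyphenolate | COc1cc(O[Li])c([Li])c(OC)c1OC | intermediate (not isolated)
16 | lithium alkoxide of 12 | CON(C)C(=O)[C@H](OC)[C@@H](O[Li])c1cc(OCc2ccccc2)c(OC)cc1OCc1ccccc1 | intermediate (not isolated)
17 | trilithium tetrahedral adduct of 15 and 16 (hemiaminal carbon undefined) | COc1cc(O[Li])c(C(O[Li])(N(C)OC)[C@H](OC)[C@@H](O[Li])c2cc(OCc3ccccc3)c(OC)cc2OCc2ccccc2)c(OC)c1OC | intermediate (not isolated)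
18 | (2R,3S)-3-[2,5-bis(benzyloxy)-4-methoxyphenyl]-3-hydroxy-1-(6-hydroxy-2,3,4-trimethoxyphenyl)-2-methoxypropan-1-one | COc1cc(O)c(C(=O)[C@H](OC)[C@@H](O)c2cc(OCc3ccccc3)c(OC)cc2OCc2ccccc2)c(OC)c1OC | intermediate (not isolated)
19 | (2R,3R)-2-[2,5-bis(benzyloxy)-4-methoxyphenyl]-3,5,6,7-tetramethoxychroman-4-one | COc1cc(OCc2ccccc2)c([C@H]2Oc3cc(OC)c(OC)c(OC)c3C(=O)[C@@H]2OC)cc1OCc1ccccc1 | intermediate
20 | (2R,3R)-2-(2,5-dihydroxy-4-methoxyphenyl)-3,5,6,7-tetramethoxychroman-4-one | COc1cc(O)c([C@H]2Oc3cc(OC)c(OC)c(OC)c3C(=O)[C@@H]2OC)cc1O | target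

**Totals.** Total step count: 8. Longest linear sequence: 6 steps (steps 1, 2, 4, 5, 7, 8).

**Steps most likely to fail**

Step 7. After acidification the benzylic cation may lose H-3 (E1) or be attacked by carbon of free trimethoxyphenol before O1 closes, which would erode the C3 configuration or divert material. The hindered aryllithium may also add slowly. The fallback sets out from 12 and 14 and comes back at 19. The anionic stage is run as before but quenched with aqueous NH4Cl, and hydroxy ketone 18 is isolated. It is then closed under Mitsunobu conditions (PPh3, DIAD, THF, 0 °C), a cation-free SN2 6-exo-tet displacement that inverts the (3S) carbinol to C2 (R) and should give 19 directly. This fallback makes no new compound (F0).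

Step 4. Addition of the boron enolate to the hindered, electron-rich ortho-alkoxybenzaldehyde may be slow, and retro-aldol or ionisation of the electron-rich benzylic carbinol on work-up may lower conversion and diastereomeric purity. The fallback sets out from 4 and comes back at 12, replacing auxiliary control by a catalytic reduction with dynamic kinetic resolution.
- Aldehyde 4 is condensed with the lithium enolate of methyl methoxyacetate (LDA, THF, −78 °C) to give methyl 3-[2,5-bis(benzyloxy)-4-methoxyphenyl]-3-hydroxy-2-methoxypropanoate F1 as a mixture of stereoisomers.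
- Dess–Martin oxidation should give the β-keto ester methyl 3-[2,5-bis(benzyloxy)-4-methoxyphenyl]-2-methoxy-3-oxopropanoate F2, whose α-centre is labile.
- Ru–TsDPEN transfer hydrogenation (HCO2H/Et3N), with the catalyst enantiomer that leads to the (3S) carbinol, should give the syn ester methyl (2R,3S)-3-[2,5-bis(benzyloxy)-4-methoxyphenyl]-3-hydroxy-2-methoxypropanoate F3.
- Aminolysis with MeNH(OMe)·HCl/AlMe3 returns 12.

Step 8. Hydrogenolytic opening of the doubly activated benzylic C2–O1 bond of the pyranone, or reduction of the ketone, may compete with O-debenzylation. The fallback sets out from 19 and comes back at 20. The benzyl ethers are removed without hydrogen by BCl3 with pentamethylbenzene as cation scavenger (CH2Cl2, −78 °C), which should leave the methyl ethers and the C2–O1 bond alone at that temperature. This fallback makes no new compound (F0).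

**Further compounds**

F0 | step 7 | none | none
F1 | step 4 | methyl 3-[2,5-bis(benzyloxy)-4-methoxyphenyl]-3-hydroxy-2-methoxypropanoate (mixture of stereoisomers) | COC(C(=O)OC)C(O)c1cc(OCc2ccccc2)c(OC)cc1OCc1ccccc1
F2 | step 4 | methyl 3-[2,5-bis(benzyloxy)-4-methoxyphenyl]-2-methoxy-3-oxopropanoate (racemic) | COC(C(=O)OC)C(=O)c1cc(OCc2ccccc2)c(OC)cc1OCc1ccccc1
F3 | step 4 | methyl (2R,3S)-3-[2,5-bis(benzyloxy)-4-methoxyphenyl]-3-hydroxy-2-methoxypropanoate | COC(=O)[C@H](OC)[C@@H](O)c1cc(OCc2ccccc2)c(OC)cc1OCc1ccccc1
F0 | step 8 | none | none
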